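The benzoquinone ring is cut at C1–C6 and C4–C5. Its C1–C4 half, O=C–C(OMe)=C(OMe)–C=O, is locally symmetric and is dimethyl squarate with the acyl–acyl bond opened by cobalt. Its C5(OMe)=C6(chromanyl) edge is a methyl ynol ether. In the last step the dimethoxymaleoylcobalt complex takes up (3S)-3-(methoxyethynyl)-6,7,8-trimethoxychroman and forms both acyl–alkyne bonds. This gives the fully substituted quinone at its final oxidation level, and the symmetry of the maleoyl half removes any regiochemical question. C3 of the chroman ring is set by an asymmetric intramolecular Stetter reaction, and the ester methoxy group of that product ends as the C5 methoxy group.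

Key step: step 8

Assumption: the enantiomer of the triazolium catalyst that gives (S)-7 is chosen by analogy with the parent 4-(2-formylphenoxy)but-2-enoates; both enantiomers of the salt are commercial.

Step 1
Reactants: 1 2,3,4-trimethoxybenzaldehyde
Product: 3 2,3,4-trimethoxyphenol, via aryl formate 2 (not isolated)
Conditions: 30% H2O2, cat. H2SO4, MeOH, rt
Reagents that add atoms: hydrogen peroxide, OO
Why: Acid-promoted Dakin oxidation, in which the electron-rich aryl group migrates to oxygen and the formate 2 is methanolysed in the same flask.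

Step 2
Reactants: 3 2,3,4-trimethoxyphenol
Product: 4 2-hydroxy-3,4,5-trimethoxybenzaldehyde
Conditions: MgCl2, Et3N, (CH2O)n, MeCN, reflux; aq. HCl work-up
Reagents that add atoms: paraformaldehyde (as formaldehyde), C=O
Why: Casnati–Skattebøl ortho-formylation through the magnesium phenoxide is ortho-specific, and C6 is the only free ortho position of 3.

Step 3
Reactants: 4 2-hydroxy-3,4,5-trimethoxybenzaldehyde; 5 methyl (E)-4-bromobut-2-enoate
Product: 6 methyl (E)-4-(6-formyl-2,3,4-trimethoxyphenoxy)but-2-enoate
Conditions: K2CO3, DMF, rt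
Reagents that add atoms: none
Why: Williamson ether synthesis by SN2 at the primary allylic bromide, run at room temperature so that the aldehyde and the E-enoate stay untouched.

Step 4
Reactants: 6 methyl (E)-4-(6-formyl-2,3,4-trimethoxyphenoxy)but-2-enoate
Product: 7 methyl 2-[(3S)-6,7,8-trimethoxy-4-oxochroman-3-yl]acetate
Conditions: aminoindanol-derived N-pentafluorophenyl triazolium tetrafluoroborate (10–20 mol%), KN(SiMe3)2 (slightly less than the salt), toluene, rt
Reagents that add atoms: none
Why: Asymmetric intramolecular Stetter reaction, in which the Breslow intermediate of the aldehyde adds 6-exo-trig to the enoate β-carbon and the chiral carbene selects the enoate face that sets C3 as (S).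

Step 5
Reactants: 7 methyl 2-[(3S)-6,7,8-trimethoxy-4-oxochroman-3-yl]acetate
Product: 9 methyl 2-[(3S)-6,7,8-trimethoxychroman-3-yl]acetate, via chroman-4-ol 8 (not isolated)
Conditions: Et3SiH (5 equiv), CF3CO2H/CH2Cl2, 0 °C to rt
Reagents that add atoms: none
Why: Kursanov–Parnes ionic hydrogenation, in which the C4 cation stabilised by O1 and the 7-methoxy group is trapped by excess silane while the ester and the aryl ethers are inert.

Step 6
Reactants: 9 methyl 2-[(3S)-6,7,8-trimethoxychroman-3-yl]acetate
Product: 11 (3S)-3-(methoxyethynyl)-6,7,8-trimethoxychroman, via ketene acetal phosphate 10 (not isolated)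
Conditions: LiN(iPr)2, THF/DMPU, −78 °C; ClP(O)(OEt)2; then t-BuLi (2.2 equiv), −78 °C; aq. NaHCO3 quench, Et3N-deactivated silica
Reagents that add atoms: diethyl chlorophosphate, CCOP(=O)(Cl)OCC (its atoms stay in 10 only and leave again)
Why: Enol phosphate route to 1-alkoxyalkynes (O-phosphorylation of the ester enolate, then base-induced β-elimination of diethyl phosphate), in which C3 lies β to the ester and is never made acidic.

Step 7
Reactants: 12 dimethyl squarate
Product: 14 chloro(dimethylglyoxime)(pyridine)(2,3-dimethoxy-1,4-dioxobut-2-ene-1,4-diyl)cobalt, via bis(triphenylphosphine) complex 13 (not isolated)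
Conditions: ClCo(PPh3)3, toluene, rt; evaporate; dimethylglyoxime, pyridine, rt; precipitate with water
Reagents that add atoms: ClCo(PPh3)3, Cl[Co-3]([P+](c1ccccc1)(c1ccccc1)c1ccccc1)([P+](c1ccccc1)(c1ccccc1)c1ccccc1)[P+](c1ccccc1)(c1ccccc1)c1ccccc1; dimethylglyoxime, CC(=NO)C(C)=NO; pyridine, c1ccncc1
Why: Oxidative addition of monovalent cobalt into the strained acyl–acyl bond of the cyclobutenedione gives the trivalent cobaltacyclopentenedione, and ligand exchange removes the phosphines that could otherwise attack a quinone product.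

Step 8
Reactants: 11 (3S)-3-(methoxyethynyl)-6,7,8-trimethoxychroman; 14 chloro(dimethylglyoxime)(pyridine)(2,3-dimethoxy-1,4-dioxobut-2-ene-1,4-diyl)cobalt
Product: 15 2,3,5-trimethoxy-6-[(3S)-6,7,8-trimethoxychroman-3-yl]cyclohexa-2,5-diene-1,4-dione
Conditions: 14 (1.3 equiv), anhydrous CoCl2 (1 equiv), 4 Å MS, ClCH2CH2Cl, 70 °C, sealed tube; work-up in air
Reagents that add atoms: none
Why: CoCl2 takes the pyridine off 14, the ynol ether 11 binds at the free site of the trivalent cobaltacyclopentenedione and inserts into one Co–acyl bond (first C–C bond), and C–C reductive elimination from the resulting seven-membered cobaltacycle joins the vinyl carbon to the second acyl carbon (second C–C bond) and releases 15 together with monovalent cobalt. The closest known reaction type is the maleoylcobalt or phthaloylcobalt plus alkyne quinone synthesis from cyclobutenediones, a metal-templated formal [4+2] cycloaddition. The one ring that closes is the six-membered quinone ring, closed by reductive elimination with contraction of the metallacycle, so no Baldwin-type constraint applies. No stereocentre is created, and the propargylic C3–H of 11 is left alone in a neutral aprotic medium, so the (S) configuration is carried through. The selectivity usually at stake, the orientation of an unsymmetrical alkyne, is void here because the C1–C4 dimethoxymaleoyl unit is symmetric and both orientations give the same quinone. Chemoselectivity rests on the methyl ynol ether, which has no β-hydrogen for retro-ene loss at 70 °C, and on dry conditions that suppress its hydration back to 9.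

Compound list
1 | 2,3,4-trimethoxybenzaldehyde | O=Cc1ccc(OC)c(OC)c1OC | starting material
2 | 2,3,4-trimethoxyphenyl formate | O=COc1ccc(OC)c(OC)c1OC | intermediate
3 | 2,3,4-trimethoxyphenol | Oc1ccc(OC)c(OC)c1OC | intermediate
4 | 2-hydroxy-3,4,5-trimethoxybenzaldehyde | O=Cc1cc(OC)c(OC)c(OC)c1O | intermediate
5 | methyl (E)-4-bromobut-2-enoate | COC(=O)/C=C/CBr | starting material
6 | methyl (E)-4-(6-formyl-2,3,4-trimethoxyphenoxy)but-2-enoate | COC(=O)/C=C/COc1c(C=O)cc(OC)c(OC)c1OC | intermediate
7 | methyl 2-[(3S)-6,7,8-trimethoxy-4-oxochroman-3-yl]acetate | COC(=O)C[C@H]1COc2c(cc(OC)c(OC)c2OC)C1=O | intermediate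
8 | methyl 2-[(3S)-4-hydroxy-6,7,8-trimethoxychroman-3-yl]acetate, both C4 epimers | COC(=O)C[C@H]1COc2c(cc(OC)c(OC)c2OC)C1O | intermediate
9 | methyl 2-[(3S)-6,7,8-trimethoxychroman-3-yl]acetate | COC(=O)C[C@H]1COc2c(cc(OC)c(OC)c2OC)C1 | intermediate
10 | diethyl 1-methoxy-2-[(3S)-6,7,8-trimethoxychroman-3-yl]ethenyl phosphate, alkene geometry open | CCOP(=O)(OCC)OC(OC)=C[C@H]1COc2c(cc(OC)c(OC)c2OC)C1 | intermediate
11 | (3S)-3-(methoxyethynyl)-6,7,8-trimethoxychroman | COC#C[C@H]1COc2c(cc(OC)c(OC)c2OC)C1 | intermediate
12 | dimethyl squarate (3,4-dimethoxycyclobut-3-ene-1,2-dione) | COC1=C(OC)C(=O)C1=O | starting material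
13 | chlorobis(triphenylphosphine)(2,3-dimethoxy-1,4-dioxobut-2-ene-1,4-diyl)cobalt, a cobaltacyclopentenedione of trivalent cobalt | COC1=C(OC)C(=O)[Co-2](Cl)([P+](c2ccccc2)(c2ccccc2)c2ccccc2)([P+](c2ccccc2)(c2ccccc2)c2ccccc2)C1=O | intermediate
14 | chloro(dimethylglyoxime)(pyridine)(2,3-dimethoxy-1,4-dioxobut-2-ene-1,4-diyl)cobalt, a cobaltacyclopentenedione of trivalent cobalt | COC1=C(OC)C(=O)[Co-3]2(Cl)([n+]3ccccc3)([N+](O)=C(C)C(C)=[N+]2O)C1=O | intermediate
15 | 2,3,5-trimethoxy-6-[(3S)-6,7,8-trimethoxychroman-3-yl]cyclohexa-2,5-diene-1,4-dione | COC1=C(OC)C(=O)C([C@H]2COc3c(cc(OC)c(OC)c3OC)C2)=C(OC)C1=O | target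

Total step count: 8. Longest linear sequence: 7 (steps 1 to 6, then step 8); step 7 is a one-step branch.

Steps most likely to fail

Step 8. Several processes could stall it:
- Alkyne uptake at the electron-rich dimethoxymaleoyl cobalt centre may be slow.
- The oxime OH groups may transfer a proton to the ynol ether, after which it is hydrated or captured.
- The quinone may stay bound to, or be reduced by, low-valent cobalt.

The fallback sets out from 11 and 12 and comes back at 15, and it builds the same ring by electrocyclic ring expansion of a squarate adduct. Syn hydrostannation of 11 with Bu3SnH and Pd(PPh3)4 should give the α-stannyl enol ether tributyl{(E)-1-methoxy-2-[(3S)-6,7,8-trimethoxychroman-3-yl]ethenyl}stannane F1. Tin–lithium exchange with n-BuLi at −78 °C gives the alkenyllithium F2. This adds 1,2 to one carbonyl of 12 to give the 4-alkenyl-4-hydroxycyclobutenone F3. Heating in toluene or xylene opens the four-membered ring to a dienylketene, which closes by a six-electron electrocyclisation and tautomerises to the hydroquinone F4. Oxidation with Ag2O gives 15.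

Step 6. Three processes could compete:
- The enolate may be phosphorylated at carbon instead of oxygen.
- t-BuLi may attack at phosphorus.
- Allylic or propargylic deprotonation at C3 may occur, with loss of the aryloxide.

The fallback sets out from 9 and comes back at 11, and it uses the classical bromination and dehydrobromination of an enol ether.
- Reduction of 9 with iBu2AlH at −78 °C gives the aldehyde F5.
- HC(OMe)3 and pyridinium tosylate in MeOH give the dimethyl acetal F6.
- Me3SiOTf and iPr2NEt remove methanol to give the methyl enol ether F7.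
- Br2 in CH2Cl2 at −78 °C adds to the enol ether faster than to the arene and gives the dibromo ether F8.
- Et3N converts this in the same flask into the bromo enol ether F9.
- LiN(iPr)2 in THF eliminates HBr to give 11.

Step 5. The configuration at C3 may erode by acid enolisation of 7 or by reversible proton loss from the C4 cation. Lactonisation of the cis epimer of 8 is a further risk. The fallback sets out from 7 and comes back at 9. It erases the stereocentre on purpose and sets it again by hydrogenation. NaBH4 and CeCl3·7H2O in MeOH give 8, now isolated. Catalytic p-TsOH in warm toluene dehydrates it to the achiral methyl 2-(6,7,8-trimethoxy-2H-chromen-3-yl)acetate F10. Asymmetric hydrogenation of this trisubstituted styrene-type alkene with [Ir(cod)(tBu-PHOX)]BArF, using the ligand enantiomer that gives (S), and H2 in CH2Cl2 gives 9.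

Further compounds
F1 | step 8 | tributyl{(E)-1-methoxy-2-[(3S)-6,7,8-trimethoxychroman-3-yl]ethenyl}stannane | CCCC[Sn](CCCC)(CCCC)/C(OC)=C/[C@H]1COc2c(cc(OC)c(OC)c2OC)C1
F2 | step 8 | {(Z)-1-methoxy-2-[(3S)-6,7,8-trimethoxychroman-3-yl]ethenyl}lithium | [Li]/C(OC)=C/[C@H]1COc2c(cc(OC)c(OC)c2OC)C1
F3 | step 8 | 4-hydroxy-2,3-dimethoxy-4-{(Z)-1-methoxy-2-[(3S)-6,7,8-trimethoxychroman-3-yl]ethenyl}cyclobut-2-en-1-one, both carbinol epimers | COC1=C(OC)C(O)(/C(OC)=C/[C@H]2COc3c(cc(OC)c(OC)c3OC)C2)C1=O
F4 | step 8 | 2,3,5-trimethoxy-6-[(3S)-6,7,8-trimethoxychroman-3-yl]benzene-1,4-diol | COc1c(OC)c(O)c([C@H]2COc3c(cc(OC)c(OC)c3OC)C2)c(OC)c1O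
F5 | step 6 | 2-[(3S)-6,7,8-trimethoxychroman-3-yl]acetaldehyde | O=CC[C@H]1COc2c(cc(OC)c(OC)c2OC)C1
F6 | step 6 | (3S)-3-(2,2-dimethoxyethyl)-6,7,8-trimethoxychroman | COC(OC)C[C@H]1COc2c(cc(OC)c(OC)c2OC)C1
F7 | step 6 | (3S)-3-(2-methoxyethenyl)-6,7,8-trimethoxychroman, E and Z | COC=C[C@H]1COc2c(cc(OC)c(OC)c2OC)C1
F8 | step 6 | (3R)-3-(1,2-dibromo-2-methoxyethyl)-6,7,8-trimethoxychroman, side-chain centres open | COC(Br)C(Br)[C@H]1COc2c(cc(OC)c(OC)c2OC)C1
F9 | step 6 | (3R)-3-(1-bromo-2-methoxyethenyl)-6,7,8-trimethoxychroman, alkene geometry open | COC=C(Br)[C@H]1COc2c(cc(OC)c(OC)c2OC)C1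
F10 | step 5 | methyl 2-(6,7,8-trimethoxy-2H-chromen-3-yl)acetate | COC(=O)CC1=Cc2cc(OC)c(OC)c(OC)c2OC1
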